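## Retrosynthetic overview

1. δ-Tocopherol 6 ⇒ open the O1–C2 bond: catalyst-controlled, proton-triggered 6-endo closure of 2-methyl-6-phytylhydroquinone 5 (the substrate of tocopherol cyclase), which sets C2 (R) in the last step.
2. 5 ⇒ quinone 4 ⇒ phenol 3: para-oxygenation of a 2,6-dialkylphenol followed by reduction, in one flask.
3. 3 ⇒ o-cresol 1 + natural (2E,7R,11R)-phytol 2 by ortho C-allylation; C4' and C8' are bought with phytol.
4. Ring order: the benzene ring is bought; the dihydropyran ring is the only ring made, and it is made last.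

Assumption 1: natural phytol is bought as the single (2E,7R,11R) isomer (chlorophyll-derived).
Assumption 2: in step 3 whichever antipode of the catalyst gives 2R is taken; the sense of induction is checked in the first run.

Catalyst of step 3: IDPi, the imidodiphosphorimidate Brønsted acid HN[P(=NSO2CF3)(O2C20H10Ar2)]2, built from two 3,3'-Ar2-BINOL units of the same configuration, Ar = 3,5-(CF3)2C6H3.

## Route

Step 1
Reactants: 1 o-cresol (2-methylphenol); 2 natural phytol, (2E,7R,11R)-3,7,11,15-tetramethylhexadec-2-en-1-ol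
Product: 3 2-methyl-6-[(2E,7R,11R)-3,7,11,15-tetramethylhexadec-2-en-1-yl]phenol
Conditions: acidic Al2O3 (Brockmann grade 1, about 2 g per mmol of 2), 1 (3 equiv), ClCH2CH2Cl, reflux, 12–24 h
Reagents that add atoms: none
Why: Alumina-templated ortho-selective Friedel–Crafts allylation of a phenol with an allylic alcohol: both partners sit on the acidic surface, the primary allylic C–O bond ionises and the only free ortho carbon attacks the CH2 terminus, so the linear E-allyl phenol forms with C7 and C11 untouched and no new stereocentre.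

Step 2
Reactants: 3 2-methyl-6-[(2E,7R,11R)-3,7,11,15-tetramethylhexadec-2-en-1-yl]phenol
Product: 5 2-methyl-6-[(2E,7R,11R)-3,7,11,15-tetramethylhexadec-2-en-1-yl]benzene-1,4-diol, via 2-methyl-6-phytyl-1,4-benzoquinone 4 (not isolated)
Conditions: Co(salen) (C16H14CoN2O2, divalent cobalt, 10 mol %), O2 (1 atm), DMF, 25 °C; then Ar purge, aq. Na2S2O4 (3 equiv), EtOAc, 25 °C, degassed work-up
Reagents that add atoms: dioxygen, O=O
Why: Cobalt–salen/O2 oxidation of a 2,6-dialkylphenol with a free para position gives the para-benzoquinone, and dithionite then reduces the quinone to the hydroquinone without touching the trisubstituted alkene or any stereocentre.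

Step 3
Reactants: 5 2-methyl-6-[(2E,7R,11R)-3,7,11,15-tetramethylhexadec-2-en-1-yl]benzene-1,4-diol
Product: 6 δ-tocopherol, (2R)-2,8-dimethyl-2-[(4R,8R)-4,8,12-trimethyltridecyl]-3,4-dihydro-2H-chromen-6-ol
Conditions: IDPi (5 mol %, enantiomer chosen for the 2R configuration of 6), cyclohexane, 5 Å MS, Ar, dark, 25 → 40 °C
Reagents that add atoms: none
Why: Proposed new method: asymmetric Brønsted-acid-catalysed intramolecular hydroaryloxylation in which the confined, strongly acidic IDPi pocket binds the phenolic OH next to the chain and protonates C2' of the E-alkene on its si face while that oxygen closes on the re face of C3' (concerted asynchronous anti addition, 6-endo, Markovnikov, the topology of tocopherol cyclase), so C2 is set as R by catalyst control with C4' and C8' as distant spectators and the other OH, meta to the chain, unable to cyclise; the closest known reaction type is the IDPi-catalysed asymmetric intramolecular hydroalkoxylation of unactivated alkenes.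

## Compound list

1 | o-cresol (2-methylphenol) | Cc1ccccc1O | starting material
2 | natural phytol, (2E,7R,11R)-3,7,11,15-tetramethylhexadec-2-en-1-ol | OC/C=C(\C)CCC[C@H](C)CCC[C@H](C)CCCC(C)C | starting material
3 | 2-methyl-6-[(2E,7R,11R)-3,7,11,15-tetramethylhexadec-2-en-1-yl]phenol | Cc1cccc(C/C=C(\C)CCC[C@H](C)CCC[C@H](C)CCCC(C)C)c1O | intermediate
4 | 2-methyl-6-[(2E,7R,11R)-3,7,11,15-tetramethylhexadec-2-en-1-yl]cyclohexa-2,5-diene-1,4-dione (2-methyl-6-phytyl-1,4-benzoquinone, formed in the flask) | CC1=CC(=O)C=C(C/C=C(\C)CCC[C@H](C)CCC[C@H](C)CCCC(C)C)C1=O | intermediate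
5 | 2-methyl-6-[(2E,7R,11R)-3,7,11,15-tetramethylhexadec-2-en-1-yl]benzene-1,4-diol | Cc1cc(O)cc(C/C=C(\C)CCC[C@H](C)CCC[C@H](C)CCCC(C)C)c1O | intermediate
6 | δ-tocopherol, (2R)-2,8-dimethyl-2-[(4R,8R)-4,8,12-trimethyltridecyl]-3,4-dihydro-2H-chromen-6-ol | Cc1cc(O)cc2c1O[C@](C)(CCC[C@H](C)CCC[C@H](C)CCCC(C)C)CC2 | target

## Step count and risks

Total step count: 3. Longest linear sequence: 3 steps (from 1 or 2 to 6).

**Most likely to fail: step 3.** The closure has no direct precedent on this substrate. The catalyst must tell methyl from the long chain at the forming tertiary ether carbon, and the free hydroquinone may tie up the acid or oxidise. Any shortfall shows as the 2S epimer, which is hard to remove.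

The fallback sets out from 3 and comes back at 6. It makes the C–O bond with a different face-selecting event and leaves the second oxygen for the end.
- Phenol 3 is cyclised by Lewis-base-catalysed enantioselective sulfenoetherification: N-(phenylsulfanyl)phthalimide, BINAM-derived selenophosphoramide (binaphthyl-N,N'-dimethyldiamine)P(=Se)N(i-Pr)2 (10 mol %), MsOH, CH2Cl2, −20 °C. The catalyst antipode is chosen so that the thiiranium ion lies on the si face of C2'. The phenol oxygen opens it at the tertiary carbon from the opposite face. This gives (2R,3S)-2,8-dimethyl-3-(phenylsulfanyl)-2-[(4R,8R)-4,8,12-trimethyltridecyl]chromane F1.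
- Raney Ni (EtOH, 50 °C) removes the sulfur and gives (2R)-2,8-dimethyl-2-[(4R,8R)-4,8,12-trimethyltridecyl]chromane F2.
- C–H borylation with [Ir(OMe)(cod)]2, 4,4'-di-tert-butyl-2,2'-bipyridine and B2pin2 (cyclohexane, 80 °C) goes to C6, the only aromatic C–H without an ortho substituent. It gives (2R)-2,8-dimethyl-6-(4,4,5,5-tetramethyl-1,3,2-dioxaborolan-2-yl)-2-[(4R,8R)-4,8,12-trimethyltridecyl]chromane F3.
- NaOH/H2O2 (THF/H2O, 0 °C, mildly acidic work-up) oxidises F3 to 6.

**Second: step 1.** o-Cresol has a free para position, so para-allylation, O-allylation or racemic ring closure on the alumina may lower the yield of 3.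

The fallback sets out from 2 and comes back at 3. It fixes the ring position with a halogen.
- PBr3 (Et2O, −10 °C) converts 2 into (2E,7R,11R)-1-bromo-3,7,11,15-tetramethylhexadec-2-ene (phytyl bromide) F4.
- Purchased 2-bromo-6-methylphenol F5 is treated with n-BuLi (2.1 equiv, Et2O, −78 → 0 °C) to give lithium 2-lithio-6-methylphenolate F6, made and used in the flask.
- F6 with CuBr·SMe2 (10 mol %) and F4 (−78 → 0 °C, water quench) gives 3 by attack at the primary allylic carbon.

**Third: step 2.** The cobalt/O2 oxidation may give diphenoquinone coupling or attack the doubly activated ArCH2–CH= position, and 5 re-oxidises easily during work-up.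

The fallback sets out from 2 and comes back at 5. The oxidation level of the ring is bought, not made.
- Purchased methylhydroquinone F7 is acylated at its unhindered 4-OH with pivaloyl chloride (pyridine, CH2Cl2, −20 °C). This gives 4-hydroxy-3-methylphenyl 2,2-dimethylpropanoate F8.
- Alumina-promoted ortho-allylation of F8 with 2 (acidic Al2O3, ClCH2CH2Cl, reflux) has only one free ortho position next to the free OH, and the para position is blocked. It gives 4-hydroxy-3-methyl-5-[(2E,7R,11R)-3,7,11,15-tetramethylhexadec-2-en-1-yl]phenyl 2,2-dimethylpropanoate F9.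
- LiAlH4 (THF, 0 °C, Ar, degassed mildly acidic work-up) removes the pivalate and gives 5.

## Further compounds

F1 | step 3 | (2R,3S)-2,8-dimethyl-3-(phenylsulfanyl)-2-[(4R,8R)-4,8,12-trimethyltridecyl]chromane | Cc1cccc2c1O[C@](C)(CCC[C@H](C)CCC[C@H](C)CCCC(C)C)[C@@H](Sc3ccccc3)C2
F2 | step 3 | (2R)-2,8-dimethyl-2-[(4R,8R)-4,8,12-trimethyltridecyl]chromane | Cc1cccc2c1O[C@](C)(CCC[C@H](C)CCC[C@H](C)CCCC(C)C)CC2
F3 | step 3 | (2R)-2,8-dimethyl-6-(4,4,5,5-tetramethyl-1,3,2-dioxaborolan-2-yl)-2-[(4R,8R)-4,8,12-trimethyltridecyl]chromane | Cc1cc(B3OC(C)(C)C(C)(C)O3)cc2c1O[C@](C)(CCC[C@H](C)CCC[C@H](C)CCCC(C)C)CC2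
F4 | step 1 | (2E,7R,11R)-1-bromo-3,7,11,15-tetramethylhexadec-2-ene (phytyl bromide) | BrC/C=C(\C)CCC[C@H](C)CCC[C@H](C)CCCC(C)C
F5 | step 1 | 2-bromo-6-methylphenol (purchased) | Cc1cccc(Br)c1O
F6 | step 1 | lithium 2-lithio-6-methylphenolate (made and used in the flask) | Cc1cccc([Li])c1O[Li]
F7 | step 2 | methylhydroquinone, 2-methylbenzene-1,4-diol (purchased) | Cc1cc(O)ccc1O
F8 | step 2 | 4-hydroxy-3-methylphenyl 2,2-dimethylpropanoate | Cc1cc(OC(=O)C(C)(C)C)ccc1O
F9 | step 2 | 4-hydroxy-3-methyl-5-[(2E,7R,11R)-3,7,11,15-tetramethylhexadec-2-en-1-yl]phenyl 2,2-dimethylpropanoate | Cc1cc(OC(=O)C(C)(C)C)cc(C/C=C(\C)CCC[C@H](C)CCC[C@H](C)CCCC(C)C)c1O
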